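**Analysis of the target**

The target (16) is a (3R)-isoflavan: a chroman, made of benzo ring A fused to the dihydropyran ring C, that carries the tetrasubstituted benzene ring B at C3. Ring A has a methoxyl at C5 and a free hydroxyl at C7. Ring B has a free hydroxyl at C2', a prenyl group at C3' and a methoxyl at C4', so the prenyl group sits between two oxygens and the four ring B substituents are contiguous. C3 is the only stereocentre, a benzylic methine between the methylene groups C2 and C4, so its configuration cannot be relayed from another centre and must come from a reagent or catalyst. C3 is configurationally safe once C2 is a CH2–O group, but it is labile whenever C2 is at the aldehyde or ester oxidation level, because its hydrogen is then benzylic and alpha to a carbonyl group. The sensitive groups are the trisubstituted prenyl alkene ortho to a phenol (acid closes it to a 2,2-dimethylchroman, hydrogenation saturates it, halogens and oxidants attack it) and two very electron-rich rings with free phenols. The synthesis is hard for three reasons: the lone stereocentre cannot be made by hydrogenating an isoflavene, four phenolic oxygens must be told apart, and the prenyl group must go onto the hindered position between two oxygens. The route rests on one feature: ring A with O1, C4a, the C5 methoxyl and the C7 hydroxyl is 5-methoxyresorcinol (11) in which one of two equivalent hydroxyls has become O1 and the carbon between that hydroxyl and the methoxyl has become C4a, while C4–C3–C2 is an acrolein unit with ring B on its alpha carbon.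

**Retrosynthetic reasoning**

16 from 15. The last change is removal of the methoxymethyl group from the C2' oxygen. That oxygen stays masked to the end for two reasons. It is the directing group for both metalations that build ring B. A free C2' hydroxyl would also compete with the ring A hydroxyl in closing ring C and give a five-membered dihydrobenzofuran. The forward reaction must cleave an aryl acetal without letting the freed phenol add to the neighbouring prenyl alkene.

15 from 14. Ring C is opened at O1–C2. Cutting here, rather than at C8a–O1 or C3–C4, leaves a primary alcohol and a phenol. The forward reaction is then a dehydrative etherification at a primary carbon that does not touch C3. Only the hydroxyl ortho to the side chain can reach C2, so the C7 hydroxyl needs no protection.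

14 from 13. C2 is raised to the aldehyde level and tied to the ring A oxygen as the lactol 13, the form in which the key step delivers it. Direct ionic deoxygenation of 13 to 15 would save a step. It needs acid, however, and passes through an oxocarbenium ion next to the C3 hydrogen, which invites elimination to the 4H-chromene, racemisation and damage to the prenyl and acetal groups. Hydride reduction followed by ring closure is milder and fixes C3 immediately.

13 from 10 and 11. Two bonds are cut, C4–C4a and O1–C2. This disconnection uses the hidden symmetry of ring A: 11 is purchased, needs no protecting group, and supplies O1, the C5 methoxyl and the C7 hydroxyl at once. The three-carbon unit arrives as the 2-arylacrolein 10 with C2 already oxidised. The forward reaction must join C4 of 11 to the methylene carbon of 10, protonate C3 enantioselectively and trap the aldehyde 12 as the lactol before it enolises. All of the stereochemical and most of the regiochemical risk of the route is concentrated here.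

10 from 9. The aldehyde is masked as the diethyl acetal 9. The free 2-arylacrolein is reactive towards itself, so it is released only just before use. The acetal also lets the three-carbon unit be attached by organometallic chemistry.

9 from 5 and 6. The bond between C1' of ring B and C3 is cut. Ring B becomes a nucleophile, the aryllithium 7 and then the arylzinc chloride 8, and the acrolein unit becomes the vinyl bromide 6. The position to be metalated is ortho to the methoxymethoxy group, the better of the two directing groups, so no halogen has to be introduced onto a ring that carries an alkene. A palladium-catalysed coupling forms the bond under neutral conditions.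

5 from 2 and 3, and 2 from 1. The prenyl group is cut off between the two oxygens. That carbon is the most acidic position of 2, so lithiation to 4 and alkylation with 3 put the prenyl group on the hindered position in one operation. Ether 2 is the methoxymethyl ether of the purchased phenol 1, whose methoxyl is the C4' methoxyl of the target.

**Alternatives that were turned down**

Alternative 1: The C3–C4 bond is made by carbene insertion, with a temporary bond between the C2' oxygen and C4 (a pterocarpan-type link) providing the ring. The diazo ester A1, with a chiral dirhodium tetracarboxylate Rh2(O2CR*)4, would insert into the benzylic ether C–H bond and give the cis-dihydrobenzofuran A2, creating C3 together with the C3–C4 bond.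
- For: enantioselective intramolecular C–H insertion of aryldiazoacetates into benzylic ether C–H bonds is an established reaction class on this substrate type. On precedent for the asymmetric step it is stronger than the chosen route.
- Against: A2 is far from the target. The ester must be reduced to C2, the benzylic C4–O bond cleaved reductively, the pivalate removed, ring C closed and the silyl ether removed.
- Against: A1 carries no prenyl group, because the electrophilic carbene and the reductive C–O cleavage are not compatible with it. The prenyl group would have to be placed at C3' on a late, polyfunctional intermediate.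
- Against: C3 in A2 is alpha to an ester, and a cis-to-trans epimerisation there would invert the one centre that matters. Ring A also needs three different oxygen protecting groups.
- Comparison: the chosen route has a less well-founded key step but is about half as long, uses ring A unprotected and installs the prenyl group at the start.

Alternative 2: The C3–C1' and C4–C4a bonds are formed across a two-carbon vinyl unit. Aryllithium 7 and the vinylboronic ester A3 form an ate complex. With the ring A triflate A4 and Pd(OAc)2 plus a chiral bisphosphine, ring B would shift from boron to the alpha carbon while the ring A aryl group is delivered to the beta carbon, giving the boronic ester A5.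
- For: two skeletal bonds and the stereocentre are formed in one convergent step by a known enantioselective reaction class. A5 has no racemisable carbonyl neighbour. On both points it is stronger than the chosen route, and it uses the same ring B nucleophile 7.
- Against: A4 is a tetraoxygenated benzene with three different oxygen substituents and a triflate flanked by two ortho groups. It takes several steps to make and is a poor substrate for oxidative addition. The migrating aryl group is also ortho-substituted.
- Against: the boron-bearing carbon is C3, so C2 is still missing. One-carbon homologation of a hindered secondary benzylic boronic ester, oxidation, desilylation, ring closure and removal of two acetals would follow.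
- Comparison: the chosen route obtains C2 from the acrolein carbonyl group and ring A from a purchased compound.

Alternative 3: Ring B itself is disconnected and built late as a cyclohexane-1,3-dione. The more substituted enolate of ketone A6 would add to methyl acrylate A7 (C1'–C6'), and the methyl-side enolate would then close onto the ester (C3'–C4') to give the dione A8.
- For: the 1,3-dioxygenation of ring B arises automatically, and alkylation between the two carbonyl groups would place the prenyl group at C3'. C3 of the chroman is beta to the ketone and cannot epimerise. On positional control of the prenyl group it equals the chosen route.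
- Against: the key step does not create the stereocentre. A6 must already be enantiopure, which requires a separate asymmetric synthesis of a 3-substituted chroman.
- Against: after A8 come C-prenylation against O-alkylation, dehydrogenative aromatisation in the presence of the prenyl alkene, and methylation of the C4' hydroxyl but not the C2' hydroxyl. The Michael addition must also take place at the more hindered alpha carbon.
- Comparison: ring B is bought as an arene in the chosen route and needs only two metalations. Alternative 3 is the longest option.

Key step: step 5

Remark on the chemistry: the sense of induction of the diamine catalyst in step 5 with a phenol nucleophile cannot be derived with certainty; the (S)-diamine is written and its enantiomer is used if the (3S)-lactol should predominate.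
Remark on the chemistry: 2-bromo-3,3-diethoxyprop-1-ene (6) is assumed to be a purchased reagent.

**Route**

Step 1
Reactants: 1 3-methoxyphenol
Product: 2 1-methoxy-3-(methoxymethoxy)benzene
Conditions: NaH, MOMCl, THF/DMF, 0 °C to rt
Reagents that add atoms: chloromethyl methyl ether (MOMCl), COCCl
Why: O-Alkylation of the sodium phenoxide with the reactive alpha-chloro ether (Williamson etherification); the methoxymethyl ether is the directing group for steps 2 and 3 and is removable with mild acid at the end.

Step 2
Reactants: 2 1-methoxy-3-(methoxymethoxy)benzene, 3 prenyl bromide (1-bromo-3-methylbut-2-ene)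
Product: 5 1-methoxy-3-(methoxymethoxy)-2-(3-methylbut-2-en-1-yl)benzene, via aryllithium 4 (not isolated)
Conditions: n-BuLi, THF, 0 °C to rt; CuI (10 mol%), 3, −40 °C to rt
Reagents that add atoms: none
Why: Directed ortho-metalation: the hydrogen between the two oxygens is the most acidic because both ether groups coordinate lithium. Copper-catalysed alkylation of 4 should take place at the primary carbon of the allylic bromide (SN2 rather than SN2'), placing the prenyl group on the hindered position.

Step 3
Reactants: 5 1-methoxy-3-(methoxymethoxy)-2-(3-methylbut-2-en-1-yl)benzene, 6 2-bromo-3,3-diethoxyprop-1-ene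
Product: 9 1-(3,3-diethoxyprop-1-en-2-yl)-4-methoxy-2-(methoxymethoxy)-3-(3-methylbut-2-en-1-yl)benzene, via aryllithium 7 (not isolated), via arylzinc chloride 8 (not isolated)
Conditions: n-BuLi, TMEDA, THF, −20 to 0 °C; ZnCl2, 0 °C to rt; 6, Pd(PPh3)4 (3 mol%), 50 °C
Reagents that add atoms: none
Why: A second directed ortho-metalation next to the methoxymethoxy group (a better lithium-coordinating director than methoxyl), transmetalation to zinc and Negishi coupling with the 1-bromovinyl acetal. The arylzinc reagent tolerates the acetal, and no electrophilic reagent that would attack the prenyl alkene is needed.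

Step 4
Reactants: 9 1-(3,3-diethoxyprop-1-en-2-yl)-4-methoxy-2-(methoxymethoxy)-3-(3-methylbut-2-en-1-yl)benzene
Product: 10 2-[4-methoxy-2-(methoxymethoxy)-3-(3-methylbut-2-en-1-yl)phenyl]prop-2-enal
Conditions: PPTS (cat.), acetone/H2O, rt; used at once
Reagents that add atoms: water, O
Why: Acid-catalysed acetal hydrolysis; the acyclic diethyl acetal of an enal ionises far more readily than the aryl methoxymethyl ether. The aldehyde is released only immediately before use because 2-arylacroleins dimerise and polymerise on storage.

Step 5
Reactants: 10 2-[4-methoxy-2-(methoxymethoxy)-3-(3-methylbut-2-en-1-yl)phenyl]prop-2-enal, 11 5-methoxyresorcinol (5-methoxybenzene-1,3-diol)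
Product: 13 (3R)-5-methoxy-3-[4-methoxy-2-(methoxymethoxy)-3-(3-methylbut-2-en-1-yl)phenyl]-3,4-dihydro-2H-chromene-2,7-diol (mixture of anomers at C2), via open-chain aldehyde 12 (not isolated)
Conditions: 11 (3 equiv), (S)-N1,N1-diethyl-3,3-dimethylbutane-1,2-diamine (20 mol%), TfOH (20 mol%), EtOAc, −20 °C, slow addition of 10
Reagents that add atoms: none
Why: Proposed new method: the primary amine of the catalyst condenses with 10 to an iminium ion (a secondary amine cannot, because of the alpha-aryl group), and C4 of 11, which is para to one hydroxyl and ortho to the other hydroxyl and to the methoxyl, adds to the unsubstituted CH2 terminus to form C4–C4a. Rearomatisation leaves an alpha-aryl enamine, to which the neighbouring protonated tertiary amine of the catalyst should hand its proton on one face of C3; this intramolecular proton transfer is the only element that sets the stereocentre. Hydrolysis releases aldehyde 12, which the ortho hydroxyl should capture by 6-exo-trig addition to the carbonyl group (O1–C2), closing ring C as lactol 13; the anomeric centre is left uncontrolled because step 6 removes it. The closest known reaction types are the primary-amine-catalysed Friedel–Crafts addition of indoles to alpha-substituted acroleins with enantioselective enamine protonation, and the amine-catalysed Friedel–Crafts alkylation–hemiacetalisation of naphthols and electron-rich phenols with enals to chroman-2-ols; their combination on a 2-arylacrolein and a free resorcinol is new. The step needs C-alkylation rather than O-alkylation (the soft beta carbon of the iminium ion and the reversibility of oxa-Michael addition favour it), attack at C4 or C6 rather than C2 of 11 (two equivalent positions para to a hydroxyl against one position between two hydroxyls), monoalkylation (excess 11, slow addition of 10), and lactol closure faster than re-enolisation of the alpha-aryl aldehyde (the hydroxyl is held five atoms from the carbonyl carbon; low temperature and a weak acid loading should also hold back dehydration to the 4H-chromene).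

Step 6
Reactants: 13 (3R)-5-methoxy-3-[4-methoxy-2-(methoxymethoxy)-3-(3-methylbut-2-en-1-yl)phenyl]-3,4-dihydro-2H-chromene-2,7-diol
Product: 14 4-[(2R)-3-hydroxy-2-[4-methoxy-2-(methoxymethoxy)-3-(3-methylbut-2-en-1-yl)phenyl]propyl]-5-methoxybenzene-1,3-diol
Conditions: NaBH4, THF/MeOH, −20 to 0 °C; aq. NH4Cl
Reagents that add atoms: none
Why: Hydride reduction of the aldehyde that is in ring–chain equilibrium with the lactol. It removes the anomeric centre and takes C2 out of the carbonyl oxidation level, after which C3 can no longer epimerise.

Step 7
Reactants: 14 4-[(2R)-3-hydroxy-2-[4-methoxy-2-(methoxymethoxy)-3-(3-methylbut-2-en-1-yl)phenyl]propyl]-5-methoxybenzene-1,3-diol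
Product: 15 (3R)-5-methoxy-3-[4-methoxy-2-(methoxymethoxy)-3-(3-methylbut-2-en-1-yl)phenyl]-3,4-dihydro-2H-chromen-7-ol
Conditions: PPh3, DIAD, THF (0.01 M), 0 °C to rt
Reagents that add atoms: none
Why: Intramolecular Mitsunobu etherification: the alkoxyphosphonium ion of the primary alcohol is displaced by the ortho phenol in a 6-exo-tet closure that the C7 hydroxyl cannot reach. The reaction takes place at C2 and leaves C3 untouched, and the methoxymethyl ether keeps the ring B oxygen from closing the competing five-membered ring.

Step 8
Reactants: 15 (3R)-5-methoxy-3-[4-methoxy-2-(methoxymethoxy)-3-(3-methylbut-2-en-1-yl)phenyl]-3,4-dihydro-2H-chromen-7-ol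
Product: 16 (3R)-3-[2-hydroxy-4-methoxy-3-(3-methylbut-2-en-1-yl)phenyl]-5-methoxy-3,4-dihydro-2H-chromen-7-ol
Conditions: HCl (1.25 M in MeOH), 0 °C to rt
Reagents that add atoms: none
Why: Acid-catalysed transacetalisation of the aryl methoxymethyl ether to methanol. Dilute acid at low temperature in methanol is chosen so that the freed C2' phenol does not add to the neighbouring prenyl alkene and the methoxymethyl cation is trapped by solvent rather than by ring A.

**Compound list**

1 | 3-methoxyphenol | COc1cccc(O)c1 | starting material
2 | 1-methoxy-3-(methoxymethoxy)benzene | COCOc1cccc(OC)c1 | intermediate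
3 | prenyl bromide (1-bromo-3-methylbut-2-ene) | CC(C)=CCBr | starting material
4 | [2-methoxy-6-(methoxymethoxy)phenyl]lithium | [Li]c1c(OC)cccc1OCOC | intermediate
5 | 1-methoxy-3-(methoxymethoxy)-2-(3-methylbut-2-en-1-yl)benzene | COCOc1cccc(OC)c1CC=C(C)C | intermediate
6 | 2-bromo-3,3-diethoxyprop-1-ene | C=C(Br)C(OCC)OCC | starting material
7 | [4-methoxy-2-(methoxymethoxy)-3-(3-methylbut-2-en-1-yl)phenyl]lithium | [Li]c1ccc(OC)c(CC=C(C)C)c1OCOC | intermediate
8 | chloro[4-methoxy-2-(methoxymethoxy)-3-(3-methylbut-2-en-1-yl)phenyl]zinc | Cl[Zn]c1ccc(OC)c(CC=C(C)C)c1OCOC | intermediate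
9 | 1-(3,3-diethoxyprop-1-en-2-yl)-4-methoxy-2-(methoxymethoxy)-3-(3-methylbut-2-en-1-yl)benzene | C=C(C(OCC)OCC)c1ccc(OC)c(CC=C(C)C)c1OCOC | intermediate
10 | 2-[4-methoxy-2-(methoxymethoxy)-3-(3-methylbut-2-en-1-yl)phenyl]prop-2-enal | C=C(C=O)c1ccc(OC)c(CC=C(C)C)c1OCOC | intermediate
11 | 5-methoxyresorcinol (5-methoxybenzene-1,3-diol) | COc1cc(O)cc(O)c1 | starting material
12 | (2R)-3-(2,4-dihydroxy-6-methoxyphenyl)-2-[4-methoxy-2-(methoxymethoxy)-3-(3-methylbut-2-en-1-yl)phenyl]propanal | COc1cc(O)cc(O)c1C[C@H](c1ccc(OC)c(CC=C(C)C)c1OCOC)C=O | intermediate
13 | (3R)-5-methoxy-3-[4-methoxy-2-(methoxymethoxy)-3-(3-methylbut-2-en-1-yl)phenyl]-3,4-dihydro-2H-chromene-2,7-diol (anomeric mixture) | COc1cc(O)cc2c1C[C@H](c1ccc(OC)c(CC=C(C)C)c1OCOC)C(O)O2 | intermediate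
14 | 4-[(2R)-3-hydroxy-2-[4-methoxy-2-(methoxymethoxy)-3-(3-methylbut-2-en-1-yl)phenyl]propyl]-5-methoxybenzene-1,3-diol | COc1cc(O)cc(O)c1C[C@H](c1ccc(OC)c(CC=C(C)C)c1OCOC)CO | intermediate
15 | (3R)-5-methoxy-3-[4-methoxy-2-(methoxymethoxy)-3-(3-methylbut-2-en-1-yl)phenyl]-3,4-dihydro-2H-chromen-7-ol | COc1cc(O)cc2c1C[C@H](c1ccc(OC)c(CC=C(C)C)c1OCOC)CO2 | intermediate
16 | (3R)-3-[2-hydroxy-4-methoxy-3-(3-methylbut-2-en-1-yl)phenyl]-5-methoxy-3,4-dihydro-2H-chromen-7-ol | COc1cc(O)cc2c1C[C@H](c1ccc(OC)c(CC=C(C)C)c1O)CO2 | target

**Step count and least certain steps**

Total step count: 8. Longest linear sequence: 8 steps (1 to 16); compounds 3, 6 and 11 are purchased and enter directly.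

Step 5 (key step). The most likely failure is erosion of enantioselectivity. The phenol is present in excess and can protonate the enamine without the catalyst, and the alpha-aryl aldehyde can re-enter the enamine manifold before the lactol closes. Attack at C2 of the resorcinol and self-condensation of the 2-arylacrolein may also lower the return.

Fallback (auxiliary-controlled alkylation, known chemistry), setting out from 5 and 11 and coming back at 14:
- Ring B acid: aryllithium 7, made from 5 as in step 3, is trapped with ethylene oxide (BF3·OEt2, THF, −78 °C) to give 2-[4-methoxy-2-(methoxymethoxy)-3-(3-methylbut-2-en-1-yl)phenyl]ethan-1-ol F1. TEMPO/PhI(OAc)2 in MeCN/water oxidises it to the arylacetic acid F2. Its mixed pivalic anhydride acylates lithiated (R)-4-benzyloxazolidin-2-one to give the imide F3.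
- Ring A electrophile: Vilsmeier–Haack formylation of 11 (POCl3, DMF) gives 2,4-dihydroxy-6-methoxybenzaldehyde F4, so the regiochemistry is settled on a simple crystalline aldehyde. Silylation (TBSCl, imidazole) gives the bis(silyl) ether F5, NaBH4 gives the benzylic alcohol F6, and CBr4/PPh3 at −20 °C gives the benzylic bromide F7, which is used crude and cold.
- Joining: the sodium enolate of F3 (NaHMDS, THF, −78 °C) is alkylated by F7 on the face opposite the benzyl group of the auxiliary (Evans alkylation), which should give the (2R)-configured imide F8. LiBH4 removes the auxiliary to give the primary alcohol F9, and TBAF frees the two phenols to give 14.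

Step 3. The most likely failure is deprotonation at the benzylic and allylic CH2 of the prenyl group in competition with ring lithiation. Lithiation next to the methoxyl rather than the methoxymethoxy group is the second risk.

Fallback (halogen in place of a second deprotonation), setting out from 1 and coming back at 7:
- 1 is acetylated to 3-methoxyphenyl acetate F10, brominated para to the methoxyl (NBS, MeCN) to 2-bromo-5-methoxyphenyl acetate F11, and methanolysed (K2CO3, MeOH) to 2-bromo-5-methoxyphenol F12.
- Tsuji–Trost O-alkylation with tert-butyl 2-methylbut-3-en-2-yl carbonate (Pd(PPh3)4, THF, 0 °C) gives the 1,1-dimethylallyl ether F13. Its aromatic Claisen rearrangement (toluene, 110 °C) can only go to the one free ortho position, between the two oxygens, and gives 6-bromo-3-methoxy-2-(3-methylbut-2-en-1-yl)phenol F14.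
- NaH/MOMCl gives the bromide F15. Bromine–lithium exchange (n-BuLi, THF, −78 °C) is faster than any deprotonation and delivers aryllithium 7 regiospecifically, which continues through 8 to 9 as in step 3.

Step 7. The most likely failure is intermolecular etherification at the free C7 hydroxyl, leading to oligomers in competition with ring closure, because two phenols are present under the Mitsunobu conditions.

Fallback (stepwise activation and closure), setting out from 14 and coming back at 15: Appel bromination (CBr4, PPh3, CH2Cl2, 0 °C) converts only the primary alcohol and gives 4-[(2R)-3-bromo-2-[4-methoxy-2-(methoxymethoxy)-3-(3-methylbut-2-en-1-yl)phenyl]propyl]-5-methoxybenzene-1,3-diol F16. K2CO3 in acetone at high dilution then closes ring C by intramolecular Williamson etherification.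

Step 8. The most likely failure is acid-promoted addition of the freed C2' hydroxyl to the prenyl double bond, forming a 2,2-dimethylchroman. Electrophilic methoxymethylation of the electron-rich ring A is the second risk.

Fallback (protecting-group exchange without Brønsted acid), setting out from 15 and coming back at 16: TMSOTf and 2,2'-bipyridyl in MeCN at 0 °C transfer the methoxymethyl group to the pyridine base and silylate both phenolic oxygens, giving the bis(trimethylsilyl) ether F17. K2CO3 in MeOH at 0 °C then removes both silyl groups.

**Further compounds**

F1 | step 5 | 2-[4-methoxy-2-(methoxymethoxy)-3-(3-methylbut-2-en-1-yl)phenyl]ethan-1-ol | OCCc1ccc(OC)c(CC=C(C)C)c1OCOC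
F2 | step 5 | 2-[4-methoxy-2-(methoxymethoxy)-3-(3-methylbut-2-en-1-yl)phenyl]acetic acid | OC(=O)Cc1ccc(OC)c(CC=C(C)C)c1OCOC
F3 | step 5 | (4R)-4-benzyl-3-{2-[4-methoxy-2-(methoxymethoxy)-3-(3-methylbut-2-en-1-yl)phenyl]acetyl}-1,3-oxazolidin-2-one | O=C1OC[C@@H](Cc2ccccc2)N1C(=O)Cc1ccc(OC)c(CC=C(C)C)c1OCOC
F4 | step 5 | 2,4-dihydroxy-6-methoxybenzaldehyde | COc1cc(O)cc(O)c1C=O
F5 | step 5 | 2,4-bis[(tert-butyldimethylsilyl)oxy]-6-methoxybenzaldehyde | COc1cc(O[Si](C)(C)C(C)(C)C)cc(O[Si](C)(C)C(C)(C)C)c1C=O
F6 | step 5 | {2,4-bis[(tert-butyldimethylsilyl)oxy]-6-methoxyphenyl}methanol | COc1cc(O[Si](C)(C)C(C)(C)C)cc(O[Si](C)(C)C(C)(C)C)c1CO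
F7 | step 5 | 2-(bromomethyl)-1,5-bis[(tert-butyldimethylsilyl)oxy]-3-methoxybenzene | COc1cc(O[Si](C)(C)C(C)(C)C)cc(O[Si](C)(C)C(C)(C)C)c1CBr
F8 | step 5 | (4R)-4-benzyl-3-[(2R)-3-{2,4-bis[(tert-butyldimethylsilyl)oxy]-6-methoxyphenyl}-2-[4-methoxy-2-(methoxymethoxy)-3-(3-methylbut-2-en-1-yl)phenyl]propanoyl]-1,3-oxazolidin-2-one | COc1cc(O[Si](C)(C)C(C)(C)C)cc(O[Si](C)(C)C(C)(C)C)c1C[C@H](c1ccc(OC)c(CC=C(C)C)c1OCOC)C(=O)N1[C@H](Cc2ccccc2)COC1=O
F9 | step 5 | (2R)-3-{2,4-bis[(tert-butyldimethylsilyl)oxy]-6-methoxyphenyl}-2-[4-methoxy-2-(methoxymethoxy)-3-(3-methylbut-2-en-1-yl)phenyl]propan-1-ol | COc1cc(O[Si](C)(C)C(C)(C)C)cc(O[Si](C)(C)C(C)(C)C)c1C[C@H](c1ccc(OC)c(CC=C(C)C)c1OCOC)CO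
F10 | step 3 | 3-methoxyphenyl acetate | COc1cccc(OC(C)=O)c1
F11 | step 3 | 2-bromo-5-methoxyphenyl acetate | COc1ccc(Br)c(OC(C)=O)c1
F12 | step 3 | 2-bromo-5-methoxyphenol | COc1ccc(Br)c(O)c1
F13 | step 3 | 1-bromo-4-methoxy-2-[(2-methylbut-3-en-2-yl)oxy]benzene | COc1ccc(Br)c(OC(C)(C)C=C)c1
F14 | step 3 | 6-bromo-3-methoxy-2-(3-methylbut-2-en-1-yl)phenol | COc1ccc(Br)c(O)c1CC=C(C)C
F15 | step 3 | 1-bromo-4-methoxy-2-(methoxymethoxy)-3-(3-methylbut-2-en-1-yl)benzene | COCOc1c(Br)ccc(OC)c1CC=C(C)C
F16 | step 7 | 4-[(2R)-3-bromo-2-[4-methoxy-2-(methoxymethoxy)-3-(3-methylbut-2-en-1-yl)phenyl]propyl]-5-methoxybenzene-1,3-diol | COc1cc(O)cc(O)c1C[C@H](c1ccc(OC)c(CC=C(C)C)c1OCOC)CBr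
F17 | step 8 | (3R)-5-methoxy-3-[4-methoxy-3-(3-methylbut-2-en-1-yl)-2-[(trimethylsilyl)oxy]phenyl]-7-[(trimethylsilyl)oxy]-3,4-dihydro-2H-chromene | COc1cc(O[Si](C)(C)C)cc2c1C[C@H](c1ccc(OC)c(CC=C(C)C)c1O[Si](C)(C)C)CO2
A1 | alternative 1 | methyl 2-diazo-2-[4-methoxy-2-({2-methoxy-6-[(2,2-dimethylpropanoyl)oxy]-4-[(triisopropylsilyl)oxy]phenyl}methoxy)phenyl]acetate | COC(=O)C(=[N+]=[N-])c1ccc(OC)cc1OCc1c(OC)cc(O[Si](C(C)C)(C(C)C)C(C)C)cc1OC(=O)C(C)(C)C
A2 | alternative 1 | methyl cis-6-methoxy-2-[2-methoxy-6-(pivaloyloxy)-4-(triisopropylsilyloxy)phenyl]-2,3-dihydro-1-benzofuran-3-carboxylate (C3 as in the target) | COC(=O)[C@H]1c2ccc(OC)cc2O[C@H]1c1c(OC)cc(O[Si](C(C)C)(C(C)C)C(C)C)cc1OC(=O)C(C)(C)C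
A3 | alternative 2 | 4,4,5,5-tetramethyl-2-vinyl-1,3,2-dioxaborolane | C=CB1OC(C)(C)C(C)(C)O1
A4 | alternative 2 | 2-[(tert-butyldimethylsilyl)oxy]-6-methoxy-4-(methoxymethoxy)phenyl trifluoromethanesulfonate | COc1cc(OCOC)cc(O[Si](C)(C)C(C)(C)C)c1OS(=O)(=O)C(F)(F)F
A5 | alternative 2 | 2-[(1R)-2-{2-[(tert-butyldimethylsilyl)oxy]-6-methoxy-4-(methoxymethoxy)phenyl}-1-[4-methoxy-2-(methoxymethoxy)-3-(3-methylbut-2-en-1-yl)phenyl]ethyl]-4,4,5,5-tetramethyl-1,3,2-dioxaborolane | COc1cc(OCOC)cc(O[Si](C)(C)C(C)(C)C)c1C[C@H](c1ccc(OC)c(CC=C(C)C)c1OCOC)B1OC(C)(C)C(C)(C)O1
A6 | alternative 3 | 1-[(3R)-5-methoxy-7-(methoxymethoxy)-3,4-dihydro-2H-chromen-3-yl]propan-2-one | CC(=O)C[C@@H]1COc2cc(OCOC)cc(OC)c2C1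
A7 | alternative 3 | methyl acrylate | C=CC(=O)OC
A8 | alternative 3 | 4-[(3R)-5-methoxy-7-(methoxymethoxy)-3,4-dihydro-2H-chromen-3-yl]cyclohexane-1,3-dione (epimers at the ring carbon) | O=C1CCC([C@@H]2COc3cc(OCOC)cc(OC)c3C2)C(=O)C1
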